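Cuts: (a) six O–benzyl bonds; (b) both C2=Cα π bonds, traced back through C2–Br/Cα–H to a saturated dimer; (c) the central Cα–Cα′ σ bond, giving two molecules of tri-O-benzylsulfuretin; (d) the C2=Cα bond of the monomer, giving 6-hydroxybenzofuran-3(2H)-one and 3,4-dihydroxybenzaldehyde.
Enabling feature: in each half Cα is both the β-carbon of the enone O=C3–C2=Cα of ring C (O1, C2, C3, C3a, C7a) and benzylic to catechol ring B. It is an acceptor site (a 4′-phenoxyl radical puts spin on C2, not on Cα), so the two units are joined reductively: the radical anion carries its spin on Cα, and coupling turns ring C of each half into an aromatic benzofuran-3-olate.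
Forward order: rings A and C are bought, ring B is attached by condensation, and the monomer is benzylated. It is then dimerised tail to tail (the union of two intact sulfuretin units that the biogenesis implies), re-oxidised by bromination/dehydrobromination, and debenzylated.
Stereochemistry: the monomer is Z by thermodynamic control, and Cα/Cα′ of the dimer are transient. Each final alkene comes from a net anti addition (new C–C bond at Cα, Br at C2 on the opposite face) followed by anti E2 loss of HBr. This moves ring B next to C3=O and Cα′ next to O1, the Z,Z geometry of the target.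

Key step: step 3

Assumption: the SMILES is read as Cα′ cis to O1 and ring B cis to C3=O at both alkenes (Z because Cα′ outranks the aryl carbon), so ring B sits on the opposite side from that in (Z)-sulfuretin; this geometry is taken to be configurationally stable in the dark at or below room temperature.

Step 1
Reactants: 1 6-hydroxybenzofuran-3(2H)-one; 2 3,4-dihydroxybenzaldehyde
Product: 3 sulfuretin
Conditions: conc. HCl (cat.), EtOH, reflux
Reagents that add atoms: none
Why: Acid-catalysed aldol (Knoevenagel-type) condensation of the C2 methylene of a benzofuran-3(2H)-one with an aryl aldehyde is the standard aurone synthesis, tolerates free phenols and should give the Z alkene (ring B cis to O1) under thermodynamic control, because a coplanar aryl group cannot sit next to C3=O.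

Step 2
Reactants: 3 sulfuretin
Product: 4 tri-O-benzylsulfuretin
Conditions: BnBr (3.3 equiv), K2CO3, DMF, 60 °C
Reagents that add atoms: benzyl bromide, BrCc1ccccc1
Why: Williamson etherification of the three phenols (3 has no enolisable C–H left) removes every acidic proton that would quench the radical anion of step 3 and leaves the Z alkene untouched.

Step 3
Reactants: 4 tri-O-benzylsulfuretin (two molecules)
Product: 6 dl-1,2-bis[3,4-bis(benzyloxy)phenyl]-1,2-bis[6-benzyloxy-3-(trimethylsilyloxy)benzofuran-2-yl]ethane, via bis-samarium benzofuran-3-olate dimer 5 (not isolated)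
Conditions: SmI2 (1.1 equiv per 4, slow addition), HMPA, THF, −78 °C; then TMSCl, −78 °C to rt; cold NaHCO3 wash, used crude
Reagents that add atoms: chlorotrimethylsilane, C[Si](C)(C)Cl; samarium diiodide, I[Sm]I (its atoms stay only in 5)
Why: SmI2–HMPA transfers one electron into the enone O=C3–C2=Cα of 4, and the samarium-bound radical anion, whose spin sits mainly on the benzylic β-carbon Cα, combines tail to tail with a second one to form the Cα–Cα′ bond, each half ending as an aromatic benzofuran-3-olate (5), which makes the coupling irreversible and removes the need for any activating group. The closest known reaction type is the SmI2- or cathode-induced β,β-hydrodimerisation of chalcones, cinnamates and 2-arylidene cycloalkanones, here stopped at the bis-enolate by O-silylation. No ring is closed. The two new stereocentres Cα and Cα′ are set only by the mutual orientation of the two radical anions (bridging of the oxygen termini by trivalent samarium should favour the dl pair that is drawn), and since both are erased in step 4 the meso isomer serves equally. The step needs β,β- rather than carbonyl (pinacol) coupling, which the substrate secures through its hindered C3 carbonyl deactivated by O1 and the 6-benzyloxy group and through the aryl-stabilised spin at Cα, and it needs dimerisation rather than a second electron transfer, which the aprotic medium, the absence of O–H groups in 4, high concentration and slow addition of one equivalent of SmI2 secure. Capture with TMSCl before any proton source arrives prevents both the aldol closure to a cyclopentanol that usually follows enone hydrodimerisation and the reductive cleavage of the C2–O1 bond that an α-aryloxy ketone would suffer.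

Step 4
Reactants: 6 bis(trimethylsilyl) dimer
Product: 8 (Z,Z)-hexa-O-benzyl derivative of the target, via 2,2′-dibromide 7 (not isolated)
Conditions: NBS (2.05 equiv), CH2Cl2, −78 °C, dark; then DBU (3 equiv), −78 to 0 °C
Reagents that add atoms: N-bromosuccinimide, O=C1CCC(=O)N1Br (its bromine stays only in 7)
Why: Electrophilic α-bromination of a silyl enol ether followed by E2 dehydrobromination: with Cα–H eclipsing the C3–OSiMe3 side (allylic 1,3-strain) NBS should reach C2 on the face anti to the bulky Cα′ substituent, and anti-periplanar loss of Cα–H and C2–Br from that diastereomer places Cα′ cis to O1 and ring B cis to C3=O, which is Z at both alkenes, while all four sp3 centres are erased.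

Step 5
Reactants: 8 (Z,Z)-hexa-O-benzyl derivative of the target
Product: 9 target
Conditions: BCl3 (excess), C6HMe5, CH2Cl2, −78 °C, dark, Ar; then H2O/THF, −78 to 0 °C
Reagents that add atoms: none
Why: Lewis-acid debenzylation of aryl benzyl ethers with pentamethylbenzene as a non-basic cation scavenger runs at −78 °C without touching enone alkenes, and the low temperature and short contact time should preserve the Z,Z geometry set in step 4.

Compound list
1 | 6-hydroxybenzofuran-3(2H)-one | O=C1COc2cc(O)ccc21 | starting material
2 | 3,4-dihydroxybenzaldehyde | O=Cc1ccc(O)c(O)c1 | starting material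
3 | sulfuretin, (Z)-2-(3,4-dihydroxybenzylidene)-6-hydroxybenzofuran-3(2H)-one | O=C1/C(=C/c2ccc(O)c(O)c2)Oc2cc(O)ccc21 | intermediate
4 | tri-O-benzylsulfuretin, (Z)-6-benzyloxy-2-[3,4-bis(benzyloxy)benzylidene]benzofuran-3(2H)-one | O=C1/C(=C/c2ccc(OCc3ccccc3)c(OCc3ccccc3)c2)Oc2cc(OCc3ccccc3)ccc21 | intermediate
5 | bis(diiodosamarium) bis(benzofuran-3-olate) of the Cα–Cα′ dimer (dl pair drawn, racemic) | I[Sm](I)Oc1c(oc2cc(OCc3ccccc3)ccc12)[C@H](c1ccc(OCc2ccccc2)c(OCc2ccccc2)c1)[C@@H](c1ccc(OCc2ccccc2)c(OCc2ccccc2)c1)c1oc2cc(OCc3ccccc3)ccc2c1O[Sm](I)I | intermediate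
6 | dl-1,2-bis[3,4-bis(benzyloxy)phenyl]-1,2-bis[6-benzyloxy-3-(trimethylsilyloxy)benzofuran-2-yl]ethane (racemic αS*,α′S* pair drawn; any meso isomer is carried along) | C[Si](C)(C)Oc1c(oc2cc(OCc3ccccc3)ccc12)[C@H](c1ccc(OCc2ccccc2)c(OCc2ccccc2)c1)[C@@H](c1ccc(OCc2ccccc2)c(OCc2ccccc2)c1)c1oc2cc(OCc3ccccc3)ccc2c1O[Si](C)(C)C | intermediate
7 | (2S*,αS*,α′S*,2′S*)-2,2′-dibromo dimer, each C2–Br anti to the Cα–Cα′ bond (racemic) | O=C1c2ccc(OCc3ccccc3)cc2O[C@]1(Br)[C@H](c1ccc(OCc2ccccc2)c(OCc2ccccc2)c1)[C@@H](c1ccc(OCc2ccccc2)c(OCc2ccccc2)c1)[C@@]1(Br)Oc2cc(OCc3ccccc3)ccc2C1=O | intermediate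
8 | (Z,Z)-hexa-O-benzyl derivative of the target (Cα′ cis to O1, ring B cis to C3=O in both halves) | O=C1/C(=C(/C(=C2\Oc3cc(OCc4ccccc4)ccc3C2=O)c2ccc(OCc3ccccc3)c(OCc3ccccc3)c2)c2ccc(OCc3ccccc3)c(OCc3ccccc3)c2)Oc2cc(OCc3ccccc3)ccc21 | intermediate
9 | target | O=C1/C(=C(/C(=C2\Oc3cc(O)ccc3C2=O)c2ccc(O)c(O)c2)c2ccc(O)c(O)c2)Oc2cc(O)ccc21 | target

Total step count: 5. Longest linear sequence: 5 steps (1 to 9).

Steps most likely to fail

Step 3. The radical anion may take up a second electron and a proton (plain 1,4-reduction). It may couple through the carbonyl carbon, close an aldol ring after partial protonation, or lose the C2–O1 bond by over-reduction. The fallback sets out from 4 and comes back at 8, bypassing steps 3 and 4 with a stereoretentive coupling of a preformed alkenyl halide. Anti addition of Br2 (CH2Cl2, −78 °C, dark) to the Z alkene of 4 should give the racemic (2R*,αS*)-2,α-dibromide F1. Anti E2 loss of Cα–H and C2–Br with Et3N should give (Z)-α-bromo-tri-O-benzylsulfuretin F2, with bromine cis to O1. Ullmann-type reductive homocoupling of this alkenyl bromide with Ni(cod)2/PPh3 in DMF (zerovalent nickel) should join the two Cα carbons with retention and give 8.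

Step 4. Facial selectivity in the bromination may be poor. The tertiary bromide may ionise, or the second elimination may run through an extended enolate, and either event would erode the geometric control. The fallback sets out from 6 and comes back at 8, separating dehydrogenation from geometry setting. DDQ (2 equiv, CH2Cl2, 0 °C) abstracts hydride from each Cα–H of the silyloxybenzofuran and should give mainly the (E,E)-hexa-O-benzyl isomer F3, with ring B cis to O1. Blue-light irradiation in toluene, the known photoisomerisation of aurone-type alkenes, should establish a photostationary mixture with the (E,Z)-hexa-O-benzyl isomer F4 and 8. Compound 8 is then separated by chromatography in the dark, and F3 and F4 are irradiated again.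

Step 5. Binding of the Lewis acid to C3=O lowers the rotation barrier of the push-pull alkene, so the geometry may leak. The freed catechols may also oxidise in air, and cleavage of six ethers may stay incomplete. The fallback sets out from 3 and comes back at 9, changing the protecting-group plan to silyl ethers that leave under nearly neutral conditions. TBSCl/imidazole in DMF should give tris-TBS-sulfuretin F5. The operations of steps 3 and 4 should then give the bis(trimethylsilyl) hexa-TBS dimer F6, the hexa-TBS 2,2′-dibromide F7 (in the flask) and the (Z,Z)-hexa-TBS derivative F8 of the target. Et3N·3HF in THF at 0 °C in the dark should release 9 without forming a phenoxide or a Lewis-acid complex.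

Further compounds
F1 | step 3 | racemic (2R*,αS*)-2,α-dibromide of 4 | O=C1c2ccc(OCc3ccccc3)cc2O[C@]1(Br)[C@@H](Br)c1ccc(OCc2ccccc2)c(OCc2ccccc2)c1
F2 | step 3 | (Z)-α-bromo-tri-O-benzylsulfuretin | O=C1/C(=C(/Br)c2ccc(OCc3ccccc3)c(OCc3ccccc3)c2)Oc2cc(OCc3ccccc3)ccc21
F3 | step 4 | (E,E)-hexa-O-benzyl isomer of 8 | O=C1/C(=C(\C(=C2\Oc3cc(OCc4ccccc4)ccc3C2=O)c2ccc(OCc3ccccc3)c(OCc3ccccc3)c2)c2ccc(OCc3ccccc3)c(OCc3ccccc3)c2)Oc2cc(OCc3ccccc3)ccc21
F4 | step 4 | (E,Z)-hexa-O-benzyl isomer of 8 | O=C1/C(=C(\C(=C2/Oc3cc(OCc4ccccc4)ccc3C2=O)c2ccc(OCc3ccccc3)c(OCc3ccccc3)c2)c2ccc(OCc3ccccc3)c(OCc3ccccc3)c2)Oc2cc(OCc3ccccc3)ccc21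
F5 | step 5 | tris-TBS-sulfuretin | O=C1/C(=C/c2ccc(O[Si](C)(C)C(C)(C)C)c(O[Si](C)(C)C(C)(C)C)c2)Oc2cc(O[Si](C)(C)C(C)(C)C)ccc21
F6 | step 5 | bis(trimethylsilyl) hexa-TBS dimer (dl pair drawn) | C[Si](C)(C)Oc1c(oc2cc(O[Si](C)(C)C(C)(C)C)ccc12)[C@H](c1ccc(O[Si](C)(C)C(C)(C)C)c(O[Si](C)(C)C(C)(C)C)c1)[C@@H](c1ccc(O[Si](C)(C)C(C)(C)C)c(O[Si](C)(C)C(C)(C)C)c1)c1oc2cc(O[Si](C)(C)C(C)(C)C)ccc2c1O[Si](C)(C)C
F7 | step 5 | hexa-TBS 2,2′-dibromide (racemic) | O=C1c2ccc(O[Si](C)(C)C(C)(C)C)cc2O[C@]1(Br)[C@H](c1ccc(O[Si](C)(C)C(C)(C)C)c(O[Si](C)(C)C(C)(C)C)c1)[C@@H](c1ccc(O[Si](C)(C)C(C)(C)C)c(O[Si](C)(C)C(C)(C)C)c1)[C@@]1(Br)Oc2cc(O[Si](C)(C)C(C)(C)C)ccc2C1=O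
F8 | step 5 | (Z,Z)-hexa-TBS derivative of the target | O=C1/C(=C(/C(=C2\Oc3cc(O[Si](C)(C)C(C)(C)C)ccc3C2=O)c2ccc(O[Si](C)(C)C(C)(C)C)c(O[Si](C)(C)C(C)(C)C)c2)c2ccc(O[Si](C)(C)C(C)(C)C)c(O[Si](C)(C)C(C)(C)C)c2)Oc2cc(O[Si](C)(C)C(C)(C)C)ccc21
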